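**Retrosynthetic overview**
- Last C–C bond: ring CH2–allylic CH2 of the side chain, from the α-sulfonyl carbanion of a cyclohexyl sulfone and the allylic bromide of the chroman half; PhSO2 and benzyl are then removed together.
- Cyclohexane ring: bond between the tertiary α-carbon of a ketone, used as its α-bromo ketone (an enolonium equivalent), and the alkene CH of geranyl phenyl sulfone; 6-endo radical closure with loss of HBr gives the ring ketone and the exocyclic methylene in one step; a catalyst-controlled reduction then fixes both ring stereocentres (axial OH).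
- Chroman: tertiary aryl ether centre by Pd-catalysed asymmetric O-allylation of a bromophenol with geranyl methyl carbonate; pyran ring by hydroboration and intramolecular Suzuki coupling; E-allylic bromide by SeO2 oxidation and Appel reaction.
- Ring order: pyran ring (step 5) and carbocycle (step 12) are built in separate branches and joined in step 14.

Assumption: the SMILES is read as (2S) at the chroman carbon and (1R,3R) in the cyclohexane, i.e. OH trans to the side chain (axial OH).

**Step 1**
Reactants: 1 2-methylbenzene-1,4-diol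
Product: 2 4-(benzyloxy)-2-methylphenol
Conditions: BnBr (1.0 equiv), K2CO3 (1.1 equiv), acetone, reflux
Reagents that add atoms: benzyl bromide, BrCc1ccccc1
Why: Williamson etherification goes mainly at the 4-OH, which is not flanked by the methyl group, and the minor regioisomer and bis-ether are removed by chromatography.

**Step 2**
Reactants: 2 4-(benzyloxy)-2-methylphenol
Product: 3 4-(benzyloxy)-2-bromo-6-methylphenol
Conditions: NBS (1.0 equiv), i-Pr2NH (10 mol %), CH2Cl2, 0 °C
Reagents that add atoms: N-bromosuccinimide, O=C1CCC(=O)N1Br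
Why: Amine-mediated electrophilic bromination of a phenol is ortho-selective, and only one position ortho to the free OH is open.

**Step 3**
Reactants: 4 geraniol
Product: 5 geranyl methyl carbonate
Conditions: ClCO2Me, pyridine, CH2Cl2, 0 °C
Reagents that add atoms: methyl chloroformate, COC(=O)Cl
Why: Simple acylation of the primary allylic alcohol gives the ionisable carbonate for the allylic substitution.

**Step 4**
Reactants: 3 4-(benzyloxy)-2-bromo-6-methylphenol; 5 geranyl methyl carbonate
Product: 6 5-(benzyloxy)-1-bromo-2-{[(3S)-3,7-dimethylocta-1,6-dien-3-yl]oxy}-3-methylbenzene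
Conditions: Pd2(dba)3·CHCl3 (2 mol %), DACH-phenyl Trost ligand (6 mol %, whichever enantiomer delivers the 3S ether), CH2Cl2, rt
Reagents that add atoms: none
Why: Trost asymmetric allylic etherification, in which zerovalent palladium ionises the carbonate and the phenoxide attacks the more substituted terminus of the π-allyl inside the chiral ligand pocket, sets the S tertiary ether centre (the sense of induction is checked on the first run).

**Step 5**
Reactants: 6 5-(benzyloxy)-1-bromo-2-{[(3S)-3,7-dimethylocta-1,6-dien-3-yl]oxy}-3-methylbenzene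
Product: 8 (2S)-6-(benzyloxy)-2,8-dimethyl-2-(4-methylpent-3-en-1-yl)-3,4-dihydro-2H-chromene, via alkylborane 7 (not isolated)
Conditions: 9-BBN (1.3 equiv), THF, 0 °C to rt; then Pd(dppf)Cl2 (5 mol %), K3PO4 (3 equiv), DMF/H2O, 60 °C
Reagents that add atoms: 9-borabicyclo[3.3.1]nonane (9-BBN), B1C2CCCC1CCC2 (its boron and carbon atoms are in 7 only)
Why: Anti-Markovnikov hydroboration of the only monosubstituted alkene followed by intramolecular B-alkyl Suzuki–Miyaura coupling with the ortho bromide closes the pyran ring without touching the tertiary ether centre.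

**Step 6**
Reactants: 8 (2S)-6-(benzyloxy)-2,8-dimethyl-2-(4-methylpent-3-en-1-yl)-3,4-dihydro-2H-chromene
Product: 9 (2E)-5-[(2S)-6-(benzyloxy)-2,8-dimethyl-3,4-dihydro-2H-chromen-2-yl]-2-methylpent-2-en-1-ol
Conditions: SeO2 (0.3 equiv), t-BuOOH (2.5 equiv), salicylic acid (10 mol %), CH2Cl2, rt
Reagents that add atoms: selenium dioxide, O=[Se]=O (oxygen carrier); tert-butyl hydroperoxide, CC(C)(C)OO (terminal oxidant)
Why: Sharpless–Umbreit allylic oxidation (ene reaction, then [2,3]-shift) hydroxylates the E-methyl of the terminal trisubstituted alkene, which fixes the E geometry of the later chain alkene.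

**Step 7**
Reactants: 9 (2E)-5-[(2S)-6-(benzyloxy)-2,8-dimethyl-3,4-dihydro-2H-chromen-2-yl]-2-methylpent-2-en-1-ol
Product: 10 (2S)-6-(benzyloxy)-2-[(3E)-5-bromo-4-methylpent-3-en-1-yl]-2,8-dimethyl-3,4-dihydro-2H-chromene
Conditions: CBr4, PPh3, CH2Cl2, 0 °C
Reagents that add atoms: carbon tetrabromide, BrC(Br)(Br)Br
Why: Appel reaction, SN2 at the primary allylic carbon without allylic shift at 0 °C; the bromide is used at once.

**Step 8**
Reactants: 11 geranyl bromide
Product: 12 [(2E)-3,7-dimethylocta-2,6-dien-1-yl]sulfonylbenzene (geranyl phenyl sulfone)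
Conditions: PhSO2Na, DMF, rt
Reagents that add atoms: sodium benzenesulfinate, [Na+].[O-]S(=O)c1ccccc1
Why: SN2 S-alkylation of the sulfinate gives the sulfone that later serves as the carbanion handle.

**Step 9**
Reactants: 12 geranyl phenyl sulfone
Product: 13 rac-2,2-dimethyl-3-[(3E)-3-methyl-5-(phenylsulfonyl)pent-3-en-1-yl]oxirane
Conditions: mCPBA (1.05 equiv), CH2Cl2, 0 °C
Reagents that add atoms: 3-chloroperbenzoic acid, OOC(=O)c1cccc(Cl)c1
Why: Prilezhaev epoxidation picks the electron-rich terminal alkene, because the other one is deactivated by the allylic sulfone.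

**Step 10**
Reactants: 13 rac-2,2-dimethyl-3-[(3E)-3-methyl-5-(phenylsulfonyl)pent-3-en-1-yl]oxirane
Product: 14 rac-(6E)-2-bromo-2,6-dimethyl-8-(phenylsulfonyl)oct-6-en-3-ol
Conditions: HBr (33% in AcOH, 1.1 equiv), CH2Cl2, −20 °C
Reagents that add atoms: hydrogen bromide, Br
Why: Acid-promoted epoxide opening with Markovnikov regiochemistry puts bromide on the tertiary carbon and leaves the secondary alcohol, so the later radical site is fixed without any enolisation question.

**Step 11**
Reactants: 14 rac-(6E)-2-bromo-2,6-dimethyl-8-(phenylsulfonyl)oct-6-en-3-ol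
Product: 15 (6E)-2-bromo-2,6-dimethyl-8-(phenylsulfonyl)oct-6-en-3-one
Conditions: Dess–Martin periodinane, CH2Cl2, rt
Reagents that add atoms: none
Why: Dess–Martin oxidation of the bromohydrin gives the tertiary α-bromo ketone under neutral conditions that do not eliminate HBr.

**Step 12 (key step)**
Reactants: 15 (6E)-2-bromo-2,6-dimethyl-8-(phenylsulfonyl)oct-6-en-3-one
Product: 16 rac-2,2-dimethyl-4-methylidene-3-[(phenylsulfonyl)methyl]cyclohexan-1-one
Conditions: Co(dmgH)2(py)Cl (10 mol %), i-Pr2NEt (1.5 equiv), MeCN, blue LEDs, rt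
Reagents that add atoms: none
Why: Proposed new method: the tertiary α-bromo ketone acts as an enolonium equivalent, since monovalent cobalt abstracts bromine to give the electrophilic α-keto radical, which closes 6-endo onto the nucleophilic trisubstituted alkene (ketone α-carbon and alkene carbon are both normally nucleophilic), and divalent cobalt then takes a hydrogen atom from the unhindered methyl group of the tertiary ring radical to give the exocyclic methylene and a cobalt hydride that the amine returns to monovalent cobalt; the closest known reactions are the cobaloxime-catalysed Heck-type cyclisation of alkyl halides under visible light and the 6-endo atom-transfer cyclisation of α-halo ketones; the new ring stereocentre is formed racemic.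

**Step 13**
Reactants: 16 rac-2,2-dimethyl-4-methylidene-3-[(phenylsulfonyl)methyl]cyclohexan-1-one
Product: 17 (1R,3R)-2,2-dimethyl-4-methylidene-3-[(phenylsulfonyl)methyl]cyclohexan-1-ol
Conditions: (S)-2-methyl-CBS-oxazaborolidine (20 mol %), BH3·SMe2 (0.7 equiv), THF, −20 °C; chromatography, then recrystallisation
Reagents that add atoms: none
Why: Corey–Bakshi–Shibata reduction under catalyst control (large group = quaternary carbon) makes the carbinol R in both enantiomers, so the (3R)-ketone gives the trans alcohol 17 with axial OH while the (3S)-ketone gives the cis diastereomer, which is separated (divergent reduction of a racemate, 50% maximum).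

**Step 14**
Reactants: 17 (1R,3R)-2,2-dimethyl-4-methylidene-3-[(phenylsulfonyl)methyl]cyclohexan-1-ol; 10 (2S)-6-(benzyloxy)-2-[(3E)-5-bromo-4-methylpent-3-en-1-yl]-2,8-dimethyl-3,4-dihydro-2H-chromene
Product: 19 (1R,3R)-3-{(3E)-6-[(2S)-6-(benzyloxy)-2,8-dimethyl-3,4-dihydro-2H-chromen-2-yl]-3-methyl-1-(phenylsulfonyl)hex-3-en-1-yl}-2,2-dimethyl-4-methylidenecyclohexan-1-ol (both epimers at the sulfonyl carbon), via dilithio sulfone dianion 18 (not isolated)
Conditions: n-BuLi (2.1 equiv), THF/DMPU, −78 °C; then 10 (0.9 equiv), −78 to −20 °C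
Reagents that add atoms: n-butyllithium, [Li]CCCC (lithium is in 18 only)
Why: Julia-type sulfone alkylation, in which the soft α-sulfonyl carbanion displaces the primary allylic bromide by SN2 with retention of the E alkene; the new sulfonyl-bearing centre is removed in the next step.

**Step 15**
Reactants: 19 (1R,3R)-3-{(3E)-6-[(2S)-6-(benzyloxy)-2,8-dimethyl-3,4-dihydro-2H-chromen-2-yl]-3-methyl-1-(phenylsulfonyl)hex-3-en-1-yl}-2,2-dimethyl-4-methylidenecyclohexan-1-ol
Product: 20 (2S)-2-{(3E)-6-[(1R,3R)-3-hydroxy-2,2-dimethyl-6-methylidenecyclohexyl]-4-methylhex-3-en-1-yl}-2,8-dimethyl-3,4-dihydro-2H-chromen-6-ol (CNP0102442.1)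
Conditions: lithium 4,4'-di-tert-butylbiphenylide (LiDBB, 8 equiv), THF, −78 °C; MeOH quench
Reagents that add atoms: none
Why: Single-electron reduction by the arene radical anion cleaves the C–S bond of the secondary sulfone (reductive desulfonylation) and the benzyl–O bond of the aryl benzyl ether in the same pot, while isolated alkenes and all stereocentres are untouched.

**Compound list**
1 | 2-methylbenzene-1,4-diol | Cc1cc(O)ccc1O | starting material
2 | 4-(benzyloxy)-2-methylphenol | Cc1cc(OCc2ccccc2)ccc1O | intermediate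
3 | 4-(benzyloxy)-2-bromo-6-methylphenol | Cc1cc(OCc2ccccc2)cc(Br)c1O | intermediate
4 | geraniol | CC(C)=CCC/C(C)=C/CO | starting material
5 | geranyl methyl carbonate | CC(C)=CCC/C(C)=C/COC(=O)OC | intermediate
6 | 5-(benzyloxy)-1-bromo-2-{[(3S)-3,7-dimethylocta-1,6-dien-3-yl]oxy}-3-methylbenzene | C=C[C@](C)(CCC=C(C)C)Oc1c(C)cc(OCc2ccccc2)cc1Br | intermediate
7 | 9-{(3R)-3-[4-(benzyloxy)-2-bromo-6-methylphenoxy]-3,7-dimethyloct-6-en-1-yl}-9-borabicyclo[3.3.1]nonane (same spatial arrangement as 6) | B1(C2CCCC1CCC2)CC[C@](C)(CCC=C(C)C)Oc1c(C)cc(OCc2ccccc2)cc1Br | intermediate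
8 | (2S)-6-(benzyloxy)-2,8-dimethyl-2-(4-methylpent-3-en-1-yl)-3,4-dihydro-2H-chromene | CC(C)=CCC[C@@]1(C)CCc2cc(OCc3ccccc3)cc(C)c2O1 | intermediate
9 | (2E)-5-[(2S)-6-(benzyloxy)-2,8-dimethyl-3,4-dihydro-2H-chromen-2-yl]-2-methylpent-2-en-1-ol | C/C(CO)=C\CC[C@@]1(C)CCc2cc(OCc3ccccc3)cc(C)c2O1 | intermediate
10 | (2S)-6-(benzyloxy)-2-[(3E)-5-bromo-4-methylpent-3-en-1-yl]-2,8-dimethyl-3,4-dihydro-2H-chromene | C/C(CBr)=C\CC[C@@]1(C)CCc2cc(OCc3ccccc3)cc(C)c2O1 | intermediate
11 | geranyl bromide | CC(C)=CCC/C(C)=C/CBr | starting material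
12 | [(2E)-3,7-dimethylocta-2,6-dien-1-yl]sulfonylbenzene | CC(C)=CCC/C(C)=C/CS(=O)(=O)c1ccccc1 | intermediate
13 | rac-2,2-dimethyl-3-[(3E)-3-methyl-5-(phenylsulfonyl)pent-3-en-1-yl]oxirane | CC1(C)OC1CC/C(C)=C/CS(=O)(=O)c1ccccc1 | intermediate
14 | rac-(6E)-2-bromo-2,6-dimethyl-8-(phenylsulfonyl)oct-6-en-3-ol | CC(C)(Br)C(O)CC/C(C)=C/CS(=O)(=O)c1ccccc1 | intermediate
15 | (6E)-2-bromo-2,6-dimethyl-8-(phenylsulfonyl)oct-6-en-3-one | CC(C)(Br)C(=O)CC/C(C)=C/CS(=O)(=O)c1ccccc1 | intermediate
16 | rac-2,2-dimethyl-4-methylidene-3-[(phenylsulfonyl)methyl]cyclohexan-1-one | C=C1CCC(=O)C(C)(C)C1CS(=O)(=O)c1ccccc1 | intermediate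
17 | (1R,3R)-2,2-dimethyl-4-methylidene-3-[(phenylsulfonyl)methyl]cyclohexan-1-ol | C=C1CC[C@@H](O)C(C)(C)[C@@H]1CS(=O)(=O)c1ccccc1 | intermediate
18 | dilithium salt of 17 (alkoxide and α-sulfonyl carbanion) | C=C1CC[C@@H]([O-])C(C)(C)[C@@H]1[CH-]S(=O)(=O)c1ccccc1.[Li+].[Li+] | intermediate
19 | (1R,3R)-3-{(3E)-6-[(2S)-6-(benzyloxy)-2,8-dimethyl-3,4-dihydro-2H-chromen-2-yl]-3-methyl-1-(phenylsulfonyl)hex-3-en-1-yl}-2,2-dimethyl-4-methylidenecyclohexan-1-ol (epimers at the sulfonyl carbon) | C=C1CC[C@@H](O)C(C)(C)[C@@H]1C(C/C(C)=C/CC[C@@]1(C)CCc2cc(OCc3ccccc3)cc(C)c2O1)S(=O)(=O)c1ccccc1 | intermediate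
20 | (2S)-2-{(3E)-6-[(1R,3R)-3-hydroxy-2,2-dimethyl-6-methylidenecyclohexyl]-4-methylhex-3-en-1-yl}-2,8-dimethyl-3,4-dihydro-2H-chromen-6-ol | C=C1CC[C@@H](O)C(C)(C)[C@@H]1CC/C(C)=C/CC[C@@]1(C)CCc2cc(O)cc(C)c2O1 | target

**Totals**
Total step count: 15.
Longest linear sequence: 8 steps (1 → 2 → 3 → 6 → 8 → 9 → 10 → 19 → 20, steps 1, 2, 4, 5, 6, 7, 14, 15; the sulfone branch, steps 8 to 15, is equally long).

**Three steps most likely to fail**

Step 4 (O-allylation of a phenol with two ortho substituents; the risks are the linear ether and an ee of only about 80–90%, which would carry through as a diastereomer that cannot be removed later). The fallback sets out from 4 and comes back at 8, and takes the tertiary centre from a Sharpless epoxidation instead. Epoxidation of 4 (Ti(OiPr)4, L-(+)-diethyl tartrate, t-BuOOH, 4 Å sieves, CH2Cl2, −20 °C) gives [(2S,3S)-3-methyl-3-(4-methylpent-3-en-1-yl)oxiran-2-yl]methanol F1. PPh3, I2 and imidazole convert it into (2R,3S)-2-(iodomethyl)-3-methyl-3-(4-methylpent-3-en-1-yl)oxirane F2, and Zn dust in AcOH/EtOH opens this reductively to (S)-linalool F3 with the C–O bond of the tertiary centre untouched. In parallel, commercial 3-bromo-5-methylphenol is brominated para to the OH (NBS, MeCN) to 3,4-dibromo-5-methylphenol F4 and benzylated (BnBr, K2CO3) to 5-(benzyloxy)-1,2-dibromo-3-methylbenzene F5. Hydroboration of F3 with 9-BBN (2.2 equiv) gives the O,C-bis(9-BBN) adduct of (S)-linalool F6, which couples (Pd(dppf)Cl2, K3PO4, 60 °C) at the less hindered bromide of F5 to give (3S)-1-[5-(benzyloxy)-2-bromo-3-methylphenyl]-3,7-dimethyloct-6-en-3-ol F7. Pd(OAc)2, 2-(di-tert-butylphosphino)-1,1'-binaphthyl and Cs2CO3 in toluene at 80 °C then form the aryl–oxygen bond with retention and give 8.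

Step 12 (cobalt-mediated ring closure; the risks are simple debromination, dehydrobromination to the enone, or the endocyclic alkene). The fallback sets out from 13 and comes back at 16, and replaces the α-keto radical by reductive epoxide opening. Cp2TiCl (trivalent titanium, made from Cp2TiCl2 and Mn dust in THF, rt) opens 13 at the tertiary carbon; the β-titanoxy radical closes 6-endo and a second titanium terminates it to the exocyclic alkene, giving rac-cis-2,2-dimethyl-4-methylidene-3-[(phenylsulfonyl)methyl]cyclohexan-1-ol F8. Dess–Martin oxidation of F8 gives 16.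

Step 13 (catalyst control may not override the ring's own facial bias, which would lower the yield or the ee of the trans alcohol). The fallback sets out from 16 and comes back at 17, and replaces asymmetric reduction by a classical resolution. Lithium tri-sec-butylborohydride (L-Selectride, THF, −78 °C) attacks from the equatorial side and gives rac-trans-2,2-dimethyl-4-methylidene-3-[(phenylsulfonyl)methyl]cyclohexan-1-ol F9. Esterification with (S)-2-methoxy-2-phenylacetic acid (DCC, DMAP) gives the (1R,3R)-alcohol (S)-methoxy(phenyl)acetate F10 and the (1S,3S)-alcohol (S)-methoxy(phenyl)acetate F11, which are separated by chromatography and crystallisation. K2CO3 in MeOH cleaves F10 to 17.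

**Further compounds**
F1 | step 4 | [(2S,3S)-3-methyl-3-(4-methylpent-3-en-1-yl)oxiran-2-yl]methanol | OC[C@@H]1O[C@@]1(C)CCC=C(C)C
F2 | step 4 | (2R,3S)-2-(iodomethyl)-3-methyl-3-(4-methylpent-3-en-1-yl)oxirane | IC[C@@H]1O[C@@]1(C)CCC=C(C)C
F3 | step 4 | (S)-linalool | C=C[C@](C)(CCC=C(C)C)O
F4 | step 4 | 3,4-dibromo-5-methylphenol | Cc1cc(O)cc(Br)c1Br
F5 | step 4 | 5-(benzyloxy)-1,2-dibromo-3-methylbenzene | Cc1cc(OCc2ccccc2)cc(Br)c1Br
F6 | step 4 | O,C-bis(9-BBN) adduct of (S)-linalool | B1(C2CCCC1CCC2)CC[C@](C)(CCC=C(C)C)OB1C2CCCC1CCC2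
F7 | step 4 | (3S)-1-[5-(benzyloxy)-2-bromo-3-methylphenyl]-3,7-dimethyloct-6-en-3-ol | Cc1cc(OCc2ccccc2)cc(CC[C@](C)(CCC=C(C)C)O)c1Br
F8 | step 12 | rac-cis-2,2-dimethyl-4-methylidene-3-[(phenylsulfonyl)methyl]cyclohexan-1-ol (both enantiomers) | C=C1CC[C@H](O)C(C)(C)[C@@H]1CS(=O)(=O)c1ccccc1.C=C1CC[C@@H](O)C(C)(C)[C@H]1CS(=O)(=O)c1ccccc1
F9 | step 13 | rac-trans-2,2-dimethyl-4-methylidene-3-[(phenylsulfonyl)methyl]cyclohexan-1-ol (both enantiomers) | C=C1CC[C@@H](O)C(C)(C)[C@@H]1CS(=O)(=O)c1ccccc1.C=C1CC[C@H](O)C(C)(C)[C@H]1CS(=O)(=O)c1ccccc1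
F10 | step 13 | (1R,3R)-2,2-dimethyl-4-methylidene-3-[(phenylsulfonyl)methyl]cyclohexyl (2S)-methoxy(phenyl)acetate | C=C1CC[C@@H](OC(=O)[C@@H](OC)c2ccccc2)C(C)(C)[C@@H]1CS(=O)(=O)c1ccccc1
F11 | step 13 | (1S,3S)-2,2-dimethyl-4-methylidene-3-[(phenylsulfonyl)methyl]cyclohexyl (2S)-methoxy(phenyl)acetate | C=C1CC[C@H](OC(=O)[C@@H](OC)c2ccccc2)C(C)(C)[C@H]1CS(=O)(=O)c1ccccc1
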